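**Retrosynthetic overview**

1. Target 15 ⇐ pivalate 14 by removal of the single protecting group on ring B (carried from step 1).
2. 14 ⇐ acyclic bis-ether 10, its constitutional isomer: one thermal operation forms the C8–prenyl bond, the C4a–C4 bond and the O1–C2 bond (allyl Claisen, then propargyl Claisen, [1,5]-H shift and oxa-6π closure).
3. Enabling feature: ring A is an acylphloroglucinol in which C8 and C4a are CH carbons, each lying between two oxygen-bearing carbons (C7/C8a and C8a/C5). Both carbon substituents can therefore be delivered by [3,3] shifts from tertiary C5 ethers on O7 and O1, while the aroyl group on C6 blocks the other ortho position of O7 and hydrogen-bonds 5-OH.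
4. 10 ⇐ 7 (tert-allylation of O7 with carbonate 9) ⇐ 5 (propargylation of O1 with 6) ⇐ Houben–Hoesch union of phloroglucinol 3 with nitrile 2.
5. Ring order: rings A and B are purchased arenes joined in step 2; the pyran (ring C) is closed last, in step 6.

Key step: step 6

Remark: the target has no stereocentre, so no stereocontrol is needed; ring A atoms carry the chromene numbering of the target (O1, C4a, C5, C6, C7, C8, C8a) in all precursors.

**Route**

Step 1
Reactants: 1 4-hydroxybenzonitrile
Product: 2 4-cyanophenyl pivalate
Conditions: PivCl, Et3N, DMAP (cat.), CH2Cl2, 0 °C to rt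
Reagents that add atoms: pivaloyl chloride, CC(C)(C)C(Cl)=O
Why: DMAP-catalysed O-acylation of a phenol gives a hindered aryl ester that should survive acid, amine base, zerovalent palladium and heat, and that mild methanolysis removes at the end.

Step 2
Reactants: 2 4-cyanophenyl pivalate; 3 phloroglucinol (anhydrous)
Product: 5 4-(2,4,6-trihydroxybenzoyl)phenyl pivalate, via ketiminium chloride 4 (not isolated)
Conditions: ZnCl2, HCl (g), Et2O, 0 °C to rt; then H2O, 90 °C
Reagents that add atoms: water, O
Why: Houben–Hoesch acylation, in which the electron-rich, threefold symmetric triol attacks the HCl/ZnCl2-activated nitrile at carbon to give one ketiminium salt (deactivated toward a second acylation) that hot water hydrolyses to the ketone.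

Step 3
Reactants: 5 4-(2,4,6-trihydroxybenzoyl)phenyl pivalate; 6 3-chloro-3-methylbut-1-yne
Product: 7 4-[2,6-dihydroxy-4-(2-methylbut-3-yn-2-yloxy)benzoyl]phenyl pivalate
Conditions: CuCl2·2H2O (cat.), DBU, MeCN, 0 °C
Reagents that add atoms: none
Why: Copper-catalysed propargylic etherification of a phenol with a tertiary propargylic chloride (copper acetylide, loss of chloride, capture of the allenylidene-type electrophile at the tertiary carbon) should alkylate only O1–H, the most acidic phenol and the one not hydrogen-bonded to the ketone.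

Step 4
Reactants: 8 2-methylbut-3-en-2-ol
Product: 9 tert-butyl 2-methylbut-3-en-2-yl carbonate
Conditions: n-BuLi, THF, −78 °C; Boc2O, −78 °C to rt; H2O
Reagents that add atoms: di-tert-butyl dicarbonate, CC(C)(C)OC(=O)OC(=O)OC(C)(C)C
Why: Alkoxycarbonylation of the lithium alkoxide of a tertiary allylic alcohol with Boc2O is a standard route to tertiary allyl carbonates for allylic substitution.

Step 5
Reactants: 7 4-[2,6-dihydroxy-4-(2-methylbut-3-yn-2-yloxy)benzoyl]phenyl pivalate; 9 tert-butyl 2-methylbut-3-en-2-yl carbonate
Product: 10 4-[2-hydroxy-6-(2-methylbut-3-en-2-yloxy)-4-(2-methylbut-3-yn-2-yloxy)benzoyl]phenyl pivalate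
Conditions: Pd(PPh3)4 (cat.), THF, 0 °C to rt
Reagents that add atoms: none
Why: Tsuji–Trost decarboxylative O-allylation, in which zerovalent palladium ionises 9 to a 1,1-dimethyl-π-allylpalladium cation and tert-butoxide, the phenoxide so formed attacks the more substituted allyl terminus under kinetic control to give the tertiary ether, and reaction should stop after one of the two equivalent ortho phenols because the remaining OH is then fully chelated to the ketone.

Step 6
Reactants: 10 4-[2-hydroxy-6-(2-methylbut-3-en-2-yloxy)-4-(2-methylbut-3-yn-2-yloxy)benzoyl]phenyl pivalate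
Product: 14 4-{[5,7-dihydroxy-2,2-dimethyl-8-(3-methylbut-2-en-1-yl)-2H-chromen-6-yl]carbonyl}phenyl pivalate, via prenylphenol propargyl ether 11 (not isolated), via allenylphenol 12 (not isolated), via ortho-quinone methide 13 (not isolated)
Conditions: o-xylene (degassed), 110 °C, then 145 °C, one pot
Reagents that add atoms: none
Why: On heating, the tertiary allyl ether on O7 should undergo an aromatic Claisen [3,3] shift to C8 and enolise to 11, after which the propargyl ether on O1 undergoes a propargyl Claisen [3,3] shift to C4a, enolisation to 12, a [1,5]-hydrogen shift from O1–H to the central allene carbon to give the Z ortho-quinone methide 13, and oxa-6π electrocyclisation. The closest known reactions are the Claisen rearrangement of aryl 1,1-dimethylallyl ethers to ortho-prenylphenols and the thermal conversion of aryl 1,1-dimethylpropargyl ethers into 2,2-dimethyl-2H-chromenes, here run in tandem in one flask. The 2H-pyran ring is closed by a thermal disrotatory 6π electrocyclisation of the 1-oxatriene of 13, which forms the O1–C2 bond after the sigmatropic shift has made the C4a–C4 bond. No stereocentre is formed; the Z geometry of the exocyclic alkene of 13 follows from the cyclic transition state of the hydrogen shift and is the geometry the ring closure needs. The step needs the prenyl group at C8 and the pyran at C4a/O1: the allyl ether should rearrange at the lower temperature and has only C8 to go to (C6 carries the aroyl group), which leaves C4a as the only free ortho carbon for the propargyl unit, and the hydrogen bond from 5-OH to the ketone, which favours the C7=C8 and C8a=C4a bond fixation, points both shifts the same way. The pyran oxygen should remain the original ether oxygen O1 because ring closure of 13 is expected to be much faster than proton exchange between the phenol oxygens in a non-polar aprotic solvent.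

Step 7
Reactants: 14 4-{[5,7-dihydroxy-2,2-dimethyl-8-(3-methylbut-2-en-1-yl)-2H-chromen-6-yl]carbonyl}phenyl pivalate
Product: 15 vismiaphenone E
Conditions: K2CO3, MeOH, rt, argon
Reagents that add atoms: none
Why: Base-mediated transesterification of the aryl pivalate (the para-aroylphenoxide is a good leaving group) should free the ring B phenol under conditions to which the chromene, the prenyl group and the chelated ketone are inert.

**Compound list**

1 | 4-hydroxybenzonitrile | N#Cc1ccc(O)cc1 | starting material
2 | 4-cyanophenyl pivalate (4-cyanophenyl 2,2-dimethylpropanoate) | CC(C)(C)C(=O)Oc1ccc(C#N)cc1 | intermediate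
3 | phloroglucinol (benzene-1,3,5-triol) | Oc1cc(O)cc(O)c1 | starting material
4 | [4-(pivaloyloxy)phenyl](2,4,6-trihydroxyphenyl)methaniminium chloride (ketiminium chloride, formed in the flask) | CC(C)(C)C(=O)Oc1ccc(C(=[NH2+])c2c(O)cc(O)cc2O)cc1.[Cl-] | intermediate
5 | 4-(2,4,6-trihydroxybenzoyl)phenyl pivalate | CC(C)(C)C(=O)Oc1ccc(C(=O)c2c(O)cc(O)cc2O)cc1 | intermediate
6 | 3-chloro-3-methylbut-1-yne | CC(C)(Cl)C#C | starting material
7 | 4-[2,6-dihydroxy-4-(2-methylbut-3-yn-2-yloxy)benzoyl]phenyl pivalate | CC(C)(C)C(=O)Oc1ccc(C(=O)c2c(O)cc(OC(C)(C)C#C)cc2O)cc1 | intermediate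
8 | 2-methylbut-3-en-2-ol | CC(C)(O)C=C | starting material
9 | tert-butyl 2-methylbut-3-en-2-yl carbonate | CC(C)(C)OC(=O)OC(C)(C)C=C | intermediate
10 | 4-[2-hydroxy-6-(2-methylbut-3-en-2-yloxy)-4-(2-methylbut-3-yn-2-yloxy)benzoyl]phenyl pivalate | CC(C)(C)C(=O)Oc1ccc(C(=O)c2c(O)cc(OC(C)(C)C#C)cc2OC(C)(C)C=C)cc1 | intermediate
11 | 4-[2,6-dihydroxy-3-(3-methylbut-2-enyl)-4-(2-methylbut-3-yn-2-yloxy)benzoyl]phenyl pivalate (formed in the flask) | CC(C)(C)C(=O)Oc1ccc(C(=O)c2c(O)cc(OC(C)(C)C#C)c(CC=C(C)C)c2O)cc1 | intermediate
12 | 4-[2,4,6-trihydroxy-3-(3-methylbuta-1,2-dienyl)-5-(3-methylbut-2-enyl)benzoyl]phenyl pivalate (formed in the flask) | CC(C)(C)C(=O)Oc1ccc(C(=O)c2c(O)c(C=C=C(C)C)c(O)c(CC=C(C)C)c2O)cc1 | intermediate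
13 | 4-{[(3Z)-2,6-dihydroxy-5-(3-methylbut-2-enyl)-3-(3-methylbut-2-enylidene)-4-oxocyclohexa-1,5-dien-1-yl]carbonyl}phenyl pivalate (formed in the flask) | O=C1C(CC=C(C)C)=C(O)C(C(=O)c2ccc(OC(=O)C(C)(C)C)cc2)=C(O)/C1=C/C=C(C)C | intermediate
14 | 4-{[5,7-dihydroxy-2,2-dimethyl-8-(3-methylbut-2-en-1-yl)-2H-chromen-6-yl]carbonyl}phenyl pivalate | CC(C)(C)C(=O)Oc1ccc(C(=O)c2c(O)c(CC=C(C)C)c3OC(C)(C)C=Cc3c2O)cc1 | intermediate
15 | vismiaphenone E, [5,7-dihydroxy-2,2-dimethyl-8-(3-methylbut-2-en-1-yl)-2H-chromen-6-yl](4-hydroxyphenyl)methanone | CC(C)=CCc1c(O)c(C(=O)c2ccc(O)cc2)c(O)c2c1OC(C)(C)C=C2 | target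

**Step count**

Total steps: 7. Longest linear sequence: 6 (steps 1, 2, 3, 5, 6, 7; step 4 is a side branch).

**Steps most likely to fail, with fallbacks**

Step 5. The phenol to be alkylated is hydrogen-bonded to the ketone and may react slowly. The tertiary ether may also re-ionise on palladium and isomerise to the linear prenyl ether, which would later deliver a reverse-prenyl group. The fallback sets out from 7 and returns at 11, moving the allyl unit through O1 instead of O7. Semihydrogenation of the alkyne of 7 (H2, Pd/CaCO3 poisoned with Pb(OAc)2, quinoline, EtOAc) should give 4-[2,6-dihydroxy-4-(2-methylbut-3-en-2-yloxy)benzoyl]phenyl pivalate F1. Claisen rearrangement of F1 in toluene at 110 °C should give 4-[2,4,6-trihydroxy-3-(3-methylbut-2-enyl)benzoyl]phenyl pivalate F2, with either ortho carbon giving the same product by symmetry. Copper-catalysed propargylation of the O1–H of F2 with 6 (CuCl2·2H2O, DBU, MeCN) should give 11 as an isolated compound. Heating 11 as in the second stage of step 6 then leads to 14.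

Step 6. The tertiary allyl group may be lost by ionisation and elimination before it rearranges, or the propargyl unit may shift to C8 before the allyl group has moved, giving the wrong regiochemistry. The fallback sets out from 7 and returns at 14, installing the two C5 units in separate operations with the pyran first. Heating 7 alone (o-xylene, 145 °C) can give only one chromene because C4a and C8 are still equivalent, namely 4-(5,7-dihydroxy-2,2-dimethyl-2H-chromene-6-carbonyl)phenyl pivalate F3. C-Prenylation of F3 at C8, the only free carbon of ring A, with 1-bromo-3-methylbut-2-ene and DBU in THF should then give 14.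

Step 2. The pivalate may be partly cleaved during the hot aqueous hydrolysis of the ketiminium salt, or the hydrolysis of the stabilised diaryl ketimine may stay incomplete. The fallback sets out from 3 and returns at 5, replacing the nitrile by an acid chloride. 4-Hydroxybenzoic acid is pivaloylated (PivCl, aqueous NaOH, 0 °C, then acidification) to 4-(pivaloyloxy)benzoic acid F4. Oxalyl chloride with catalytic DMF in CH2Cl2 converts F4 into 4-(pivaloyloxy)benzoyl chloride F5. Friedel–Crafts acylation of 3 with F5 (AlCl3, PhNO2, rt, then ice and dilute HCl) should give 5 directly, with no imine to hydrolyse.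

**Further compounds**

F1 | step 5 | 4-[2,6-dihydroxy-4-(2-methylbut-3-en-2-yloxy)benzoyl]phenyl pivalate | CC(C)(C)C(=O)Oc1ccc(C(=O)c2c(O)cc(OC(C)(C)C=C)cc2O)cc1
F2 | step 5 | 4-[2,4,6-trihydroxy-3-(3-methylbut-2-enyl)benzoyl]phenyl pivalate | CC(C)(C)C(=O)Oc1ccc(C(=O)c2c(O)cc(O)c(CC=C(C)C)c2O)cc1
F3 | step 6 | 4-(5,7-dihydroxy-2,2-dimethyl-2H-chromene-6-carbonyl)phenyl pivalate | CC(C)(C)C(=O)Oc1ccc(C(=O)c2c(O)cc3OC(C)(C)C=Cc3c2O)cc1
F4 | step 2 | 4-(pivaloyloxy)benzoic acid | CC(C)(C)C(=O)Oc1ccc(C(=O)O)cc1
F5 | step 2 | 4-(pivaloyloxy)benzoyl chloride | CC(C)(C)C(=O)Oc1ccc(C(Cl)=O)cc1
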